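| setting | Sunday's | Tuesday's | flask |
|---|---|---|---|
| left-handed substrate | 0.10 M | 0.10 M | 0.10 M |
| right-handed substrate | 0.10 M | 0.10 M | 0.10 M |
| partner | 0.15 M (fed, over 50 min) | 0.15 M (fed, over 50 min) | 0.150 M (fed, over 50 min) |
| precatalyst | 11 mM | 24 mM | 16 mM |
| remark | run made earlier | run made earlier |  |
| time |  |  | 8.0 h |

- Sunday's (time / h: left-handed product / %, right-handed product / %): 0.417: 11.0, 6.1; 0.667: 24.4, 15.0; 0.833: 32.0, 21.3; 1.33: 38.6, 27.8; 2.00: 39.9, 30.4; 3.00: 39.6, 28.8; 5.00: 39.9, 30.1
- Tuesday's (time / h: left-handed product / %, right-handed product / %): 0.250: 4.5, 2.4; 0.667: 27.2, 17.1; 1.33: 38.9, 27.1; 2.00: 38.6, 27.0; 3.00: 39.8, 27.7; 4.00: 39.0, 28.0; 5.00: 38.5, 27.2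

(readings scatter by 0.5 percentage points)

- catalyst is single-handed; left-handed substrate and right-handed substrate are mirror images of each other, charged as a racemate, each of them at the stated concentration
- steps that have been proposed: partner + catalyst + left-handed substrate -> catalyst + left-handed product; partner + catalyst + right-handed substrate -> catalyst + right-handed product; partner + precatalyst -> catalyst + spent reagent
- the reaction counts as stopped when no species that holds the left-handed substrate and right-handed substrate together changes by six tenths of a point or more over the second half of the time

- which holds at 8.0 h: what has brought the reaction to rest, or that it has not come to rest (no working catalyst is left / it is still moving / the partner has run out first / all of the left-handed substrate has reacted)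
- the left-handed product standing at 8.0 h, as a percentage of the left-handed substrate and right-handed substrate together charged
- the right-handed product standing at 8.0 h, as a percentage of the left-handed substrate and right-handed substrate together charged
- the right-handed substrate standing at 8.0 h, as a percentage of the left-handed substrate and right-handed substrate together charged

Count the partner first. By the proposed steps each product takes one partner, so the bench rule divides the partner charge by both substrates together. In the flask, as in Sunday's and Tuesday's runs, this gives:

partner cover = 75.0 % of the substrates

The late readings of both products together average 69.6 % in Sunday's run and 66.5 % in Tuesday's. The shortfall under the cover is thus 5.4 percentage points with 11 mM of precatalyst and a larger 8.5 points with 24 mM, as expected if activation also takes partner. Interpolating by precatalyst gives this reckoning for the flask: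

shortfall = 6.6 points
product total = 68.4 %

The rule counts on a partner charge too short for both substrates and the precatalyst together. The border is where this ratio reaches one:

partner / (substrates + precatalyst) = 0.694

The flask lies below that border, which makes the partner the limiting reagent. The total in Sunday's run reads 70.3 % at 2.00 h and 70.0 % at 5.00 h, that in Tuesday's run 65.6 % at 2.00 h and 65.7 % at 5.00 h, and the asked time is 9.60 feed lengths.

The forecast answers: the partner has run out first, with left-handed product 39.5 %, right-handed product 28.5 % and right-handed substrate 21.5 %. Its ground is this: “More precatalyst gives less product, so the partner is the limit, and activation consumes part of it.” Its two printed product values add to 68.0 %, which differs from the reckoning above by 0.37 points.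

The flask gives: the partner has run out first, with left-handed product 39.8 %, right-handed product 29.0 % and right-handed substrate 21.0 %.

    partner + catalyst + left-handed substrate → catalyst + left-handed product (k = 2.20 L² mol⁻² s⁻¹)
    partner + catalyst + right-handed substrate → catalyst + right-handed product (k = 1.20 L² mol⁻² s⁻¹)
    partner + precatalyst → catalyst + spent reagent (k = 0.0150 L mol⁻¹ s⁻¹)

In the flask, the product steps and activation ran while partner stood there: 18.7 % of its charge at 0.833 h, and 0 % at 4.00 h. Activation had 87 % of its turnover up to the asked time behind it by 0.800 h, 23.6 % of the catalyst charge stood as precatalyst at 8.00 h, and the product total ended 6.1 points under the cover, beside spent reagent equal to 6.11 % of the substrates. The neighbour charged with 0.26 M of partner has a cover of 130 % and a border ratio of 1.20; it ends with 50.0 % left-handed product, 50.0 % right-handed product and 17 % of its partner charge unused.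

The readings come from a simulation with made-up constants, noise included.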